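Millimolar per minute is the unit to read this flask in: solid reagent enters the solution, and a radical chain turns coupling partner and substrate into product.

substrate 0.097 M; solid reagent 1.00 equiv; initiator 2.6 mol%; time 5.0 h

- why nothing more happens at 5.0 h, or that something still does (for what has run out or reacted, a solid counts together with what of it has only dissolved) (the coupling partner has run out first / it is still moving / all of the substrate has reacted / forward and back rates have come level)
- conversion of substrate at 5.0 h
- amount of product at 5.0 h, in percent of the substrate charged

- percent here means substrate units held: one ended chains counts as two
- where a step has two of a species, its rate is k times that concentration squared, and two are used at each turn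
- solid reagent is a solid; its amount is given per volume of the solution
- at the start none of the solid reagent is in solution
- the reaction counts as stopped when no species that holds the substrate changes by six tenths of a point or more over the second half of the time
- run time (flask): 5.0 h

    coupling partner + first chain carrier ⇌ product + second chain carrier (K1 = 0.561, k1 = 77800 /M/s)
    solid reagent ⇌ coupling partner, rate k2*(cs2 - [coupling partner]) while solid is left; crystals form when [coupling partner] > cs2 (cs2 = 43 mM, k2 = 0.00440 /min)
    substrate + initiating radical → capped initiator + first chain carrier (k3 = 2.63 × 10⁵ /M/s)
    2 first chain carrier → ended chains (k4 = 2 × 10⁷ /M/s)
    coupling partner → decomposed reagent (k5 = 0.00199 /min)
    substrate + second chain carrier → by-product + first chain carrier (k6 = 46200 /M/s)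
    initiator → 2 initiating radical (k7 = 0.00159 /min)
    first chain carrier → ended carrier (k8 = 13.5 /min)

My quantity is 0.189 mM/min, the feed ceiling: solubility times dissolution coefficient, the rate at which solid reagent enters a solution empty of coupling partner. You can test whether it binds in this flask by turning constants into times. Balancing radicals from the initiator against ended chains puts first chain carrier near 5.78 × 10⁻⁸ M, so coupling partner lasts 3.71 min in the chain. That is far shorter than the 227 min of dissolving and the 503 min of decomposing, so dissolving is the rate-limiting step. When product equals substrate, second chain carrier falls back 3.00 times as often as it goes on. That lifts the standing coupling partner to 2.81 mM, far below the solubility, so the feed stays near its ceiling.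

Now turn the settings by hand. Time: while solid remains and the feed holds at its ceiling, product grows in proportion to it, and the ceiling allows 58.5% of the charge by 5.0 h. Substrate: the same feed is spread over more, so the percentages fall as its amount rises. Initiator: more of it shortens the time coupling partner lasts and lowers the stock, which is small against the ceiling, but its radicals also cap more substrate. Solid reagent: the feed law holds no term for its amount while solid remains, and at the ceiling this charge lasts 8.54 h, longer than the run. Taking off the stock, I commit to product 55.6%. Adding the substrate capped by initiating radicals gives conversion 57.6%, and the end state is it is still moving.

The forecast, lower than my figures, says it is still moving, conversion 50% and product 48%, on the ground that “product builds at about the dissolution limit”. The simulation gives it is still moving, conversion 53.7% and product 51.7%, and with each setting moved alone by one common factor, the shifts in conversion, at most, run time (14 points), then substrate (12 points), then initiator (1.2 points), then solid reagent (under 0.05 points).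

In this flask at 2.46 h, coupling partner is made 1.05 times as fast as it is used, each step taken net, and product ends at 51.7%, below the ceiling's 58.5%. In the neighbour flask with 0.24 M of substrate, equivalents and loading held, the same feed ceiling gives 23.6%, and product there stands at 22.6%.

All constants belong to no real substance; the run is a simulation.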